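**Retrosynthetic overview**

- The strategy rests on C9: this quaternary carbon carries the C17=C18 vinyl group and the E-configured C7=C8 styrenyl link to ring A (the benzene ring bearing the ether oxygen), and these two olefins are the two halves of one cyclopropene C=C bond opened by a styrene. C9' with C17'=C18' and C7'=C8' to ring B (the phenol ring) is the same motif.
- Endgame: desilylation, the C12=C13 isopropylidene by Wittig reaction, acetal hydrolysis. Key disconnection: C7=C8 and C17=C18 by Ru-catalysed enantioselective ring-opening cross-metathesis of ring A styrene 17 with the achiral cyclopropene 21.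
- 17 comes from ring A aldehyde 16 by Wittig methylenation; 16 comes from the same metathesis run first on cyclopropene 13 with 4-silyloxystyrene 14 to set C9'.
- 13 comes from an isopropenyl group (dibromocarbene addition, monoreduction, dehydrobromination). C12' comes from a CBS reduction of ketone 8, which comes from a Weinreb amide and the homoallyl Grignard reagent 7 after O–C13' ether formation between 4-hydroxybenzaldehyde and the bromoisobutyrate.
- No ring of the target is built, since both benzene rings are bought. Only two transient three-membered rings are made and opened, the lower-unit cyclopropene first and the upper-unit cyclopropene second.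

Key step: step 18

Assumption: the axial configuration of the binaphthyl aryloxide of the Ru catalyst is taken to be the one that gives S at C9' and C9 in steps 11 and 18 (bakuchiol numbering, primed locants for the lower unit).

**Route**

Step 1
Reactants: 1 4-hydroxybenzaldehyde; 2 ethyl 2-bromo-2-methylpropanoate
Product: 3 ethyl 2-(4-formylphenoxy)-2-methylpropanoate
Conditions: K2CO3, DMF, 80 °C (bromo ester in excess)
Reagents that add atoms: none
Why: Williamson-type O-alkylation of the phenoxide by the tertiary α-bromo ester forms the hindered aryl–O–C13' bond, the excess of the bromo ester making up for what is lost to E2 elimination.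

Step 2
Reactants: 3 ethyl 2-(4-formylphenoxy)-2-methylpropanoate
Product: 4 ethyl 2-[4-(1,3-dioxolan-2-yl)phenoxy]-2-methylpropanoate
Conditions: HOCH2CH2OH, TsOH·H2O (cat.), toluene, reflux, Dean–Stark
Reagents that add atoms: ethylene glycol, OCCO
Why: Acid-catalysed acetalisation under azeotropic removal of water masks the ring A aldehyde against the organomagnesium, borane, hydroxide and tert-butoxide reagents of steps 3 to 10.

Step 3
Reactants: 4 ethyl 2-[4-(1,3-dioxolan-2-yl)phenoxy]-2-methylpropanoate
Product: 5 2-[4-(1,3-dioxolan-2-yl)phenoxy]-N-methoxy-N,2-dimethylpropanamide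
Conditions: MeNH(OMe)·HCl, i-PrMgCl, THF, −20 → 0 °C
Reagents that add atoms: N,O-dimethylhydroxylamine hydrochloride, CNOC.Cl
Why: Aminolysis of the ester by the chloromagnesium amide formed in the flask gives the Weinreb amide and leaves the acetal untouched.

Step 4
Reactants: 6 4-bromo-2-methylbut-1-ene
Product: 7 (3-methylbut-3-en-1-yl)magnesium bromide (titrated THF stock solution, one batch divided between the two branches)
Conditions: Mg turnings, I2 (crystal), THF, 40 °C; titrated and kept under argon
Reagents that add atoms: magnesium, [Mg]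
Why: Insertion of magnesium into the primary C–Br bond gives the homoallylic Grignard reagent, which keeps its constitution in THF and is therefore prepared once as a stock solution for the ketone synthesis and for the acetal synthesis.

Step 5
Reactants: 5 2-[4-(1,3-dioxolan-2-yl)phenoxy]-N-methoxy-N,2-dimethylpropanamide; 7 (3-methylbut-3-en-1-yl)magnesium bromide
Product: 8 2-[4-(1,3-dioxolan-2-yl)phenoxy]-2,6-dimethylhept-6-en-3-one
Conditions: THF, 0 °C → rt; aq. NH4Cl
Reagents that add atoms: none
Why: Weinreb ketone synthesis, in which the chelated tetrahedral intermediate holds back a second addition so that the C11'–C12' bond forms cleanly.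

Step 6
Reactants: 8 2-[4-(1,3-dioxolan-2-yl)phenoxy]-2,6-dimethylhept-6-en-3-one
Product: 9 (3S)-2-[4-(1,3-dioxolan-2-yl)phenoxy]-2,6-dimethylhept-6-en-3-ol (C3 is C12')
Conditions: (R)-2-methyl-CBS-oxazaborolidine (0.3 equiv), catecholborane, toluene, −78 → −30 °C
Reagents that add atoms: none
Why: Corey–Bakshi–Shibata reduction, in which the ketone binds the oxazaborolidine with the bulky C(CH3)2OAr group turned away from the catalyst so that the (R) catalyst should deliver hydride to the face that gives the 12'S alcohol, while catecholborane leaves the isopropenyl group alone.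

Step 7
Reactants: 9 (3S)-2-[4-(1,3-dioxolan-2-yl)phenoxy]-2,6-dimethylhept-6-en-3-ol
Product: 10 tert-butyl({(3S)-2-[4-(1,3-dioxolan-2-yl)phenoxy]-2,6-dimethylhept-6-en-3-yl}oxy)dimethylsilane
Conditions: TBSCl, imidazole, DMAP (cat.), DMF, 50 °C
Reagents that add atoms: tert-butyldimethylsilyl chloride, CC(C)(C)[Si](C)(C)Cl
Why: Silyl ether formation protects the C12' hydroxyl before the carbene step, the chloride with imidazole being chosen over the triflate so that the aryl dioxolane is not activated.

Step 8
Reactants: 10 tert-butyl({(3S)-2-[4-(1,3-dioxolan-2-yl)phenoxy]-2,6-dimethylhept-6-en-3-yl}oxy)dimethylsilane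
Product: 11 2-[4-({(3S)-3-[(tert-butyldimethylsilyl)oxy]-5-(2,2-dibromo-1-methylcyclopropyl)-2-methylpentan-2-yl}oxy)phenyl]-1,3-dioxolane (both epimers at the ring carbon)
Conditions: CHBr3, 50% aq. NaOH, BnEt3NCl (cat.), CH2Cl2, rt
Reagents that add atoms: bromoform, BrC(Br)Br
Why: Phase-transfer generation of dibromocarbene and its [2+1] cycloaddition to the only olefin present, an electron-rich 1,1-disubstituted one, under basic conditions that acetal and silyl ether tolerate.

Step 9
Reactants: 11 dibromocyclopropane of the lower unit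
Product: 12 2-[4-({(3S)-5-(2-bromo-1-methylcyclopropyl)-3-[(tert-butyldimethylsilyl)oxy]-2-methylpentan-2-yl}oxy)phenyl]-1,3-dioxolane (diastereomer mixture)
Conditions: EtMgBr, Ti(OiPr)4 (5 mol%), Et2O, rt
Reagents that add atoms: none
Why: Titanium-catalysed hydrodebromination of a gem-dibromocyclopropane by EtMgBr stops at the monobromide and tolerates acetal and silyl ether.

Step 10
Reactants: 12 monobromocyclopropane of the lower unit
Product: 13 2-[4-({(3S)-3-[(tert-butyldimethylsilyl)oxy]-2-methyl-5-(1-methylcycloprop-2-en-1-yl)pentan-2-yl}oxy)phenyl]-1,3-dioxolane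
Conditions: KOtBu, DMSO, rt
Reagents that add atoms: none
Why: Base-induced 1,2-dehydrobromination gives the 3,3-disubstituted cyclopropene, all diastereomers of 12 converging on one compound and the lack of hydrogen at C3 blocking isomerisation.

Step 11
Reactants: 13 lower-unit cyclopropene; 14 tert-butyl(4-ethenylphenoxy)dimethylsilane
Product: 15 2-[4-({(3S,6S,7E)-3-[(tert-butyldimethylsilyl)oxy]-8-{4-[(tert-butyldimethylsilyl)oxy]phenyl}-6-ethenyl-2,6-dimethyloct-7-en-2-yl}oxy)phenyl]-1,3-dioxolane (C6 is C9')
Conditions: RuCl(=CH-C6H4-2-OiPr)(L) (5 mol%), L = 1-mesityl-3-(2'-oxido-1,1'-binaphthalen-2-yl)-4,5-dihydroimidazol-2-ylidene (antipode chosen for 9'S), THF, 22 °C, the styrene in fivefold excess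
Reagents that add atoms: none
Why: Ru-catalysed enantioselective ring-opening cross-metathesis, a 1:1 addition of the styrene across the opened cyclopropene in which the ring B benzylidene approaches syn to the C3 methyl and the chiral carbene–aryloxide ligand picks the diastereotopic olefinic carbon, so that C9' should form as S with E geometry under catalyst control and without influence from remote C12'.

Step 12
Reactants: 15 ring A dioxolane of the lower unit
Product: 16 4-({(3S,6S,7E)-3-[(tert-butyldimethylsilyl)oxy]-8-{4-[(tert-butyldimethylsilyl)oxy]phenyl}-6-ethenyl-2,6-dimethyloct-7-en-2-yl}oxy)benzaldehyde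
Conditions: PPTS, acetone/H2O, 40 °C
Reagents that add atoms: water, O
Why: Mild acid hydrolysis of an electron-rich aryl acetal, under which the aryl silyl ether and the hindered secondary silyl ether should stay intact.

Step 13
Reactants: 16 ring A aldehyde
Product: 17 1-ethenyl-4-({(3S,6S,7E)-3-[(tert-butyldimethylsilyl)oxy]-8-{4-[(tert-butyldimethylsilyl)oxy]phenyl}-6-ethenyl-2,6-dimethyloct-7-en-2-yl}oxy)benzene (ring A styrene)
Conditions: Ph3PCH3Br, KN(SiMe3)2 (slightly less than the salt), THF, 0 °C → rt
Reagents that add atoms: methyltriphenylphosphonium bromide, C[P+](c1ccccc1)(c1ccccc1)c1ccccc1.[Br-]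
Why: Wittig methylenation of the aryl aldehyde, run with no free base left over that could attack the aryl silyl ether.

Step 14
Reactants: 7 (3-methylbut-3-en-1-yl)magnesium bromide
Product: 18 5,5-dimethoxy-2-methylpent-1-ene
Conditions: HC(OMe)3, THF/toluene, 80 °C (part of the THF distilled off); aq. NH4Cl
Reagents that add atoms: trimethyl orthoformate, COC(OC)OC
Why: Bodroux–Chichibabin reaction, in which the Grignard reagent displaces one methoxide of the orthoformate and gives the one-carbon-homologated aldehyde directly as its dimethyl acetal (the future C12).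

Step 15
Reactants: 18 5,5-dimethoxy-2-methylpent-1-ene
Product: 19 1,1-dibromo-2-(3,3-dimethoxypropyl)-2-methylcyclopropane (racemic)
Conditions: CHBr3, 50% aq. NaOH, BnEt3NCl (cat.), CH2Cl2, rt
Reagents that add atoms: bromoform, BrC(Br)Br
Why: Phase-transfer dibromocarbene [2+1] cycloaddition to the 1,1-disubstituted olefin, the acetal being inert to base.

Step 16
Reactants: 19 1,1-dibromo-2-(3,3-dimethoxypropyl)-2-methylcyclopropane
Product: 20 1-bromo-2-(3,3-dimethoxypropyl)-2-methylcyclopropane (diastereomer mixture)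
Conditions: EtMgBr, Ti(OiPr)4 (5 mol%), Et2O, rt
Reagents that add atoms: none
Why: Titanium-catalysed monoreduction of the gem-dibromide by EtMgBr, as in step 9.

Step 17
Reactants: 20 1-bromo-2-(3,3-dimethoxypropyl)-2-methylcyclopropane
Product: 21 3-(3,3-dimethoxypropyl)-3-methylcycloprop-1-ene
Conditions: KOtBu, DMSO, rt; pentane extraction, distillation under reduced pressure, stored cold
Reagents that add atoms: none
Why: 1,2-Dehydrobromination to the achiral 3,3-disubstituted cyclopropene, as in step 10.

Step 18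
Reactants: 17 ring A styrene; 21 3-(3,3-dimethoxypropyl)-3-methylcycloprop-1-ene
Product: 22 1-[(1E,3S)-3-ethenyl-6,6-dimethoxy-3-methylhex-1-en-1-yl]-4-({(3S,6S,7E)-3-[(tert-butyldimethylsilyl)oxy]-8-{4-[(tert-butyldimethylsilyl)oxy]phenyl}-6-ethenyl-2,6-dimethyloct-7-en-2-yl}oxy)benzene (protected target, C12 as dimethyl acetal)
Conditions: RuCl(=CH-C6H4-2-OiPr)(L) (5–10 mol%), L as in step 11 (enantiomer selected for 9S), THF, 22 °C, two equivalents of the cyclopropene added by syringe pump over several hours
Reagents that add atoms: none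
Why: The Ru isopropoxybenzylidene is exchanged for the ring A benzylidene of 17, which adds in a [2+2] manner across the strained C=C of 21 from the face syn to the methyl group; cycloreversion of the ruthenacyclobutane opens the three-membered ring irreversibly to the neopentyl-type alkylidene Ru=C17H–C9, and a further molecule of 17 turns this into the C17=C18 vinyl group while handing back the benzylidene, so that the overall change is a 1:1 addition of 17 to 21 in which every atom of both partners is kept. The closest known reaction type is the Ru- or Mo-catalysed enantioselective ring-opening cross-metathesis of 3,3-disubstituted cyclopropenes with styrenes. No ring closes: one ring opens and the two bonds C7=C8 and C17=C18 form. C9 is the only new stereocentre and should be set as S by the chiral carbene–binaphtholate ligand, which decides which of the two enantiotopic olefinic carbons is joined to the benzylidene carbon once the methyl group has fixed the face of approach; C9' and C12' lie too far away to interfere, so the diastereomer ratio should mirror the selectivity of the catalyst. The step needs E geometry at C7=C8, which should follow from the trans-disposed substituents of the metallacyclobutane, and chemoselectivity for the ring A vinyl group, which is secured because the C17'=C18' vinyl and the C7'=C8' olefin both flank a quaternary carbon and are too hindered to enter the cycle. C12 is carried as a dimethyl acetal because a prenyl olefin would be captured by the intermediate alkylidene in a five-membered ring closure, and slow addition of 21 keeps the styrene in excess over the cyclopropene so that oligomerisation of 21 is held back.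

Step 19
Reactants: 22 protected target carrying C12 as dimethyl acetal
Product: 23 (4S,5E)-4-ethenyl-4-methyl-6-[4-({(3S,6S,7E)-3-[(tert-butyldimethylsilyl)oxy]-8-{4-[(tert-butyldimethylsilyl)oxy]phenyl}-6-ethenyl-2,6-dimethyloct-7-en-2-yl}oxy)phenyl]hex-5-enal (C12 aldehyde)
Conditions: PPTS, acetone/H2O, rt
Reagents that add atoms: water, O
Why: Mild acid hydrolysis of an aliphatic dimethyl acetal, which should be faster than cleavage of the aryl silyl ether or the hindered secondary silyl ether.

Step 20
Reactants: 23 C12 aldehyde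
Product: 24 1-[(1E,3S)-3-ethenyl-3,7-dimethylocta-1,6-dien-1-yl]-4-({(3S,6S,7E)-3-[(tert-butyldimethylsilyl)oxy]-8-{4-[(tert-butyldimethylsilyl)oxy]phenyl}-6-ethenyl-2,6-dimethyloct-7-en-2-yl}oxy)benzene (bis-silyl ether of the target)
Conditions: i-PrPPh3I, n-BuLi, THF, 0 °C; then the aldehyde, −78 °C → rt
Reagents that add atoms: isopropyltriphenylphosphonium iodide, CC(C)[P+](c1ccccc1)(c1ccccc1)c1ccccc1.[I-]
Why: Wittig olefination of the unhindered aldehyde with the unstabilised isopropylidene ylide installs C12=C13, a double bond with no geometry to control.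

Step 21
Reactants: 24 bis-silyl ether of the target
Product: 25 (12'S)-bisbakuchiol C
Conditions: Bu4NF, THF, rt → 45 °C; aq. NH4Cl
Reagents that add atoms: none
Why: Fluoride-induced desilylation frees the ring B phenol at once and the hindered C12' alcohol on warming, and nothing else in the molecule is sensitive to fluoride or mild base.

**Compound list**

1 | 4-hydroxybenzaldehyde | O=Cc1ccc(O)cc1 | starting material
2 | ethyl 2-bromo-2-methylpropanoate | CCOC(=O)C(C)(C)Br | starting material
3 | ethyl 2-(4-formylphenoxy)-2-methylpropanoate | CCOC(=O)C(C)(C)Oc1ccc(C=O)cc1 | intermediate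
4 | ethyl 2-[4-(1,3-dioxolan-2-yl)phenoxy]-2-methylpropanoate | CCOC(=O)C(C)(C)Oc1ccc(C2OCCO2)cc1 | intermediate
5 | 2-[4-(1,3-dioxolan-2-yl)phenoxy]-N-methoxy-N,2-dimethylpropanamide | CON(C)C(=O)C(C)(C)Oc1ccc(C2OCCO2)cc1 | intermediate
6 | 4-bromo-2-methylbut-1-ene | C=C(C)CCBr | starting material
7 | (3-methylbut-3-en-1-yl)magnesium bromide, THF stock solution | C=C(C)CC[Mg]Br | intermediate
8 | 2-[4-(1,3-dioxolan-2-yl)phenoxy]-2,6-dimethylhept-6-en-3-one | C=C(C)CCC(=O)C(C)(C)Oc1ccc(C2OCCO2)cc1 | intermediate
9 | (3S)-2-[4-(1,3-dioxolan-2-yl)phenoxy]-2,6-dimethylhept-6-en-3-ol | O1CCOC1c2ccc(OC(C)(C)[C@@H](O)CCC(C)=C)cc2 | intermediate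
10 | tert-butyl({(3S)-2-[4-(1,3-dioxolan-2-yl)phenoxy]-2,6-dimethylhept-6-en-3-yl}oxy)dimethylsilane | O1CCOC1c2ccc(OC(C)(C)[C@@H](O[Si](C)(C)C(C)(C)C)CCC(C)=C)cc2 | intermediate
11 | 2-[4-({(3S)-3-[(tert-butyldimethylsilyl)oxy]-5-(2,2-dibromo-1-methylcyclopropyl)-2-methylpentan-2-yl}oxy)phenyl]-1,3-dioxolane, both ring epimers | O1CCOC1c2ccc(OC(C)(C)[C@@H](O[Si](C)(C)C(C)(C)C)CCC3(C)CC3(Br)Br)cc2 | intermediate
12 | 2-[4-({(3S)-5-(2-bromo-1-methylcyclopropyl)-3-[(tert-butyldimethylsilyl)oxy]-2-methylpentan-2-yl}oxy)phenyl]-1,3-dioxolane, diastereomer mixture | O1CCOC1c2ccc(OC(C)(C)[C@@H](O[Si](C)(C)C(C)(C)C)CCC3(C)CC3Br)cc2 | intermediate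
13 | 2-[4-({(3S)-3-[(tert-butyldimethylsilyl)oxy]-2-methyl-5-(1-methylcycloprop-2-en-1-yl)pentan-2-yl}oxy)phenyl]-1,3-dioxolane | O1CCOC1c2ccc(OC(C)(C)[C@@H](O[Si](C)(C)C(C)(C)C)CCC3(C)C=C3)cc2 | intermediate
14 | tert-butyl(4-ethenylphenoxy)dimethylsilane | C=Cc1ccc(O[Si](C)(C)C(C)(C)C)cc1 | starting material
15 | 2-[4-({(3S,6S,7E)-3-[(tert-butyldimethylsilyl)oxy]-8-{4-[(tert-butyldimethylsilyl)oxy]phenyl}-6-ethenyl-2,6-dimethyloct-7-en-2-yl}oxy)phenyl]-1,3-dioxolane | O1CCOC1c2ccc(OC(C)(C)[C@@H](O[Si](C)(C)C(C)(C)C)CC[C@@](C)(C=C)/C=C/c3ccc(O[Si](C)(C)C(C)(C)C)cc3)cc2 | intermediate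
16 | 4-({(3S,6S,7E)-3-[(tert-butyldimethylsilyl)oxy]-8-{4-[(tert-butyldimethylsilyl)oxy]phenyl}-6-ethenyl-2,6-dimethyloct-7-en-2-yl}oxy)benzaldehyde | O=Cc1ccc(OC(C)(C)[C@@H](O[Si](C)(C)C(C)(C)C)CC[C@@](C)(C=C)/C=C/c2ccc(O[Si](C)(C)C(C)(C)C)cc2)cc1 | intermediate
17 | ring A styrene, 1-ethenyl-4-({(3S,6S,7E)-3-[(tert-butyldimethylsilyl)oxy]-8-{4-[(tert-butyldimethylsilyl)oxy]phenyl}-6-ethenyl-2,6-dimethyloct-7-en-2-yl}oxy)benzene | C=Cc1ccc(OC(C)(C)[C@@H](O[Si](C)(C)C(C)(C)C)CC[C@@](C)(C=C)/C=C/c2ccc(O[Si](C)(C)C(C)(C)C)cc2)cc1 | intermediate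
18 | 5,5-dimethoxy-2-methylpent-1-ene | C=C(C)CCC(OC)OC | intermediate
19 | 1,1-dibromo-2-(3,3-dimethoxypropyl)-2-methylcyclopropane, racemic | COC(OC)CCC1(C)CC1(Br)Br | intermediate
20 | 1-bromo-2-(3,3-dimethoxypropyl)-2-methylcyclopropane, diastereomer mixture | COC(OC)CCC1(C)CC1Br | intermediate
21 | 3-(3,3-dimethoxypropyl)-3-methylcycloprop-1-ene | COC(OC)CCC1(C)C=C1 | intermediate
22 | 1-[(1E,3S)-3-ethenyl-6,6-dimethoxy-3-methylhex-1-en-1-yl]-4-({(3S,6S,7E)-3-[(tert-butyldimethylsilyl)oxy]-8-{4-[(tert-butyldimethylsilyl)oxy]phenyl}-6-ethenyl-2,6-dimethyloct-7-en-2-yl}oxy)benzene | C=C[C@@](C)(/C=C/c1ccc(OC(C)(C)[C@@H](O[Si](C)(C)C(C)(C)C)CC[C@@](C)(C=C)/C=C/c2ccc(O[Si](C)(C)C(C)(C)C)cc2)cc1)CCC(OC)OC | intermediate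
23 | (4S,5E)-4-ethenyl-4-methyl-6-[4-({(3S,6S,7E)-3-[(tert-butyldimethylsilyl)oxy]-8-{4-[(tert-butyldimethylsilyl)oxy]phenyl}-6-ethenyl-2,6-dimethyloct-7-en-2-yl}oxy)phenyl]hex-5-enal | C=C[C@@](C)(/C=C/c1ccc(OC(C)(C)[C@@H](O[Si](C)(C)C(C)(C)C)CC[C@@](C)(C=C)/C=C/c2ccc(O[Si](C)(C)C(C)(C)C)cc2)cc1)CCC=O | intermediate
24 | bis(tert-butyldimethylsilyl) ether of (12'S)-bisbakuchiol C, 1-[(1E,3S)-3-ethenyl-3,7-dimethylocta-1,6-dien-1-yl]-4-({(3S,6S,7E)-3-[(tert-butyldimethylsilyl)oxy]-8-{4-[(tert-butyldimethylsilyl)oxy]phenyl}-6-ethenyl-2,6-dimethyloct-7-en-2-yl}oxy)benzene | C=C[C@@](C)(/C=C/c1ccc(OC(C)(C)[C@@H](O[Si](C)(C)C(C)(C)C)CC[C@@](C)(C=C)/C=C/c2ccc(O[Si](C)(C)C(C)(C)C)cc2)cc1)CCC=C(C)C | intermediate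
25 | (12'S)-bisbakuchiol C, 4-[(1E,3S,6S)-3-ethenyl-7-{4-[(1E,3S)-3-ethenyl-3,7-dimethylocta-1,6-dien-1-yl]phenoxy}-6-hydroxy-3,7-dimethyloct-1-en-1-yl]phenol | C=C[C@@](C)(/C=C/c1ccc(OC(C)(C)[C@@H](O)CC[C@@](C)(C=C)/C=C/c2ccc(O)cc2)cc1)CCC=C(C)C | target

**Step count and risks**

Total: 21 steps. Longest linear sequence: 16 steps (steps 1–3, 5–13, then 18–21). The Grignard stock solution (step 4) feeds steps 5 and 14, and the cyclopropene branch (steps 14–17) joins at step 18.

Steps most likely to fail:

1. Step 18 (key step). The catalyst may not tell the cyclopropene face syn to methyl from the face syn to the CH2CH2CH(OMe)2 arm well enough. Both enantiotopic olefinic carbons would then be attacked and C9 would form as a poorly separable diastereomer mixture. Oligomerisation of the cyclopropene may also outrun the cross-metathesis, and E/Z control at C7=C8 may be incomplete. The fallback sets out from aldehyde 16 and comes back at 24. Aldehyde 16 is homologated with lithiated trimethylsilyldiazomethane (Colvin rearrangement, THF, −78 °C → rt) to the ring A aryl alkyne F1. Hydroalumination with i-Bu2AlH and NiCl2(PPh3)2 (3 mol%) in THF at 22 °C gives the (E)-alkenylalane F2. This is used at once in a copper-catalysed enantioselective SN2' allylic substitution (CuCl2·2H2O, a chiral sulfonate-bearing imidazolinium salt as carbene precursor, THF, −15 °C) on geranyl diethyl phosphate F3, itself made from geraniol with ClP(O)(OEt)2, Et3N and DMAP. Attack at the trisubstituted carbon builds C9 with its methyl, the C17=C18 vinyl group, the E styrenyl link and the complete prenyl arm, so that 24 forms directly; the ligand antipode is chosen for 9S.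

2. Step 11. The same face and olefinic-carbon selection may be poor for the arm that carries C12', giving a C9' epimer mixture, and the bulky substrate may slow catalyst turnover. The fallback sets out from 10 and comes back at 15. Oxidative cleavage of the isopropenyl group (K2OsO4·2H2O cat., NaIO4, 2,6-lutidine, dioxane/H2O) gives the methyl ketone F4. Horner–Wadsworth–Emmons reaction with triethyl phosphonoacetate and NaH gives, after removal of the Z isomer, the (E)-enoate F5. Reduction with i-Bu2AlH at −78 °C gives the allylic alcohol F6, and ClP(O)(OEt)2 with Et3N and DMAP gives the allylic phosphate F7. In parallel, commercial 4-[(tert-butyldimethylsilyl)oxy]benzaldehyde is converted by the Colvin rearrangement into tert-butyl(4-ethynylphenoxy)dimethylsilane F8, which is hydroaluminated with i-Bu2AlH and NiCl2(PPh3)2 to the (E)-alkenylalane F9. The copper-catalysed enantioselective SN2' substitution of F7 by F9 (CuCl2·2H2O, chiral sulfonate-bearing imidazolinium salt) then builds C9' with its vinyl and E styrenyl groups and gives 15.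

3. Step 6. Hydride delivery may show incomplete facial control if the α-aryloxy oxygen competes for the boron centres and erodes the large/small differentiation. Slow reduction of the hindered ketone may also leave room for hydroboration of the isopropenyl group. The fallback sets out from ketone 8 and comes back at 9. Reduction with NaBH4 in MeOH gives the racemic alcohol F10. Acylation with (1S,4R)-camphanic chloride (pyridine, DMAP) gives two diastereomeric esters that are separated by chromatography or crystallisation, the (3S)-camphanate F11 being kept and the (3R)-camphanate F12 removed. Saponification of F11 with LiOH in THF/MeOH/H2O releases 9.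

**Further compounds**

F1 | step 18 | ring A aryl alkyne, the 4-ethynylphenyl ether corresponding to 16 | C#Cc1ccc(OC(C)(C)[C@@H](O[Si](C)(C)C(C)(C)C)CC[C@@](C)(C=C)/C=C/c2ccc(O[Si](C)(C)C(C)(C)C)cc2)cc1
F2 | step 18 | (E)-alkenyl(diisobutyl)alane from F1 | CC(C)C[Al](CC(C)C)/C=C/c1ccc(OC(C)(C)[C@@H](O[Si](C)(C)C(C)(C)C)CC[C@@](C)(C=C)/C=C/c2ccc(O[Si](C)(C)C(C)(C)C)cc2)cc1
F3 | step 18 | geranyl diethyl phosphate | CC(C)=CCC/C(C)=C/COP(=O)(OCC)OCC
F4 | step 11 | (5S)-5-[(tert-butyldimethylsilyl)oxy]-6-[4-(1,3-dioxolan-2-yl)phenoxy]-6-methylheptan-2-one | O1CCOC1c2ccc(OC(C)(C)[C@@H](O[Si](C)(C)C(C)(C)C)CCC(C)=O)cc2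
F5 | step 11 | ethyl (2E,6S)-6-[(tert-butyldimethylsilyl)oxy]-7-[4-(1,3-dioxolan-2-yl)phenoxy]-3,7-dimethyloct-2-enoate | O1CCOC1c2ccc(OC(C)(C)[C@@H](O[Si](C)(C)C(C)(C)C)CC/C(C)=C/C(=O)OCC)cc2
F6 | step 11 | (2E,6S)-6-[(tert-butyldimethylsilyl)oxy]-7-[4-(1,3-dioxolan-2-yl)phenoxy]-3,7-dimethyloct-2-en-1-ol | O1CCOC1c2ccc(OC(C)(C)[C@@H](O[Si](C)(C)C(C)(C)C)CC/C(C)=C/CO)cc2
F7 | step 11 | diethyl phosphate of F6 | O1CCOC1c2ccc(OC(C)(C)[C@@H](O[Si](C)(C)C(C)(C)C)CC/C(C)=C/COP(=O)(OCC)OCC)cc2
F8 | step 11 | tert-butyl(4-ethynylphenoxy)dimethylsilane | C#Cc1ccc(O[Si](C)(C)C(C)(C)C)cc1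
F9 | step 11 | (E)-{2-[4-(tert-butyldimethylsilyloxy)phenyl]ethenyl}diisobutylalane | CC(C)C[Al](CC(C)C)/C=C/c1ccc(O[Si](C)(C)C(C)(C)C)cc1
F10 | step 6 | racemic 2-[4-(1,3-dioxolan-2-yl)phenoxy]-2,6-dimethylhept-6-en-3-ol | O1CCOC1c2ccc(OC(C)(C)C(O)CCC(C)=C)cc2
F11 | step 6 | (1S,4R)-camphanate of the (3S)-alcohol | O1CCOC1c2ccc(OC(C)(C)[C@@H](OC(=O)[C@@]34CC[C@@](C)(C(=O)O3)C4(C)C)CCC(C)=C)cc2
F12 | step 6 | (1S,4R)-camphanate of the (3R)-alcohol | O1CCOC1c2ccc(OC(C)(C)[C@H](OC(=O)[C@@]34CC[C@@](C)(C(=O)O3)C4(C)C)CCC(C)=C)cc2
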